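Remark on the chemistry: eudesmane numbering (C1–C15; ring A = C1–C5 and C10, ring B = C5–C10) is used for every intermediate, acyclic ones included, and α/β refer to the usual eudesmane orientation in which C14 is β.

## Analysis of the target

The target is a eudesmane, a trans-fused decalin, with a methyl acrylate at C7 (C11–C13, C12 as the ester carbon), an exocyclic methylene at C4 (C15), an angelate (Z-2-methylbut-2-enoate) on O3 and a tertiary allylic hydroperoxide at the ring-fusion carbon C5. It has four stereocentres: the quaternary C10 with its methyl C14 β, C7 with the acrylate β and equatorial (cis to C14 across ring B), C5 with the hydroperoxy group α (trans to C14), and C3 with the ester oxygen β and equatorial (cis to C14, trans to the hydroperoxide). The sensitive groups are the hydroperoxide (reduction, acid- or base-induced fragmentation), the angelate (Z to E isomerisation to the tiglate under nucleophilic or basic conditions), and the α-substituted acrylate (conjugate addition). The difficulty is the contiguous C3–C4–C5 array wedged against the quaternary C10, together with the fact that the hydroperoxide survives no reductive, strongly basic or metal-catalysed step and must therefore come last. That array is the signature of a Schenck ene reaction on a 3β-acyloxy-4-ene, so the real problem is a 4-ene with oxygen at C3, a quaternary C10 and a C7 side chain. In that 4-ene, C3, C4=C5 and C10 are one half of a cyclohexa-1,4-diene: C4 and C5 can come from an alkyne and C3–C2–C1–C10 from a 1-oxygenated diene, and if the two are tied through C6–C9 the same cycloaddition also closes ring B. The strategy rests on this retron.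

## Retrosynthetic reasoning

**C5–O and C4=C15.** Target 24 is traced to angelate 23 by a retro-Schenck ene reaction, which returns the C5 oxygen and puts a hydrogen back on C15 to restore the tetrasubstituted C4=C5 alkene. The cut is made here because the hydroperoxide tolerates none of the other chemistry. The forward reaction has to deliver oxygen to C5 on the α face and take hydrogen from C15 rather than from C3 or C6.

**O3–acyl and C3–H.** Ester 23 is cut at the ester bond into alcohol 20 and angelic acid 21, and 20 is traced to enone 19. Acylation is placed after all oxidations so that the angelate meets no oxidant or base. The enone is wanted for two reasons: it keeps C4=C5 electron-poor during the C12 oxidation, and the axial C14 methyl directs hydride to the α face of C3.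

**C12 oxidation level.** Ester 19 goes back through acid 18 and enal 17 to (+)-α-cyperone 15. No carbon–carbon bond is cut: the acrylate is treated as an oxidised isopropenyl group. The gain is that the side chain is an inert spectator through all organometallic steps and can come from the chiral pool.

**C1–C2 saturation and the C3 carbonyl.** Enone 15 is traced to cross-conjugated dienone 13 and then to the doubly allylic ether 12. This puts back the C1=C2 alkene and turns C3 into an sp3 ether carbon, which is the cyclohexa-1,4-diene needed for the cycloaddition. Forward, an oxidation at C3 removes the C3 stereocentre, and a conjugate reduction must choose the disubstituted enone arm over the tetrasubstituted one.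

**C5–C10 and C3–C4 (key disconnection).** Cycloadduct 12 is opened to the acyclic dienyne 11. These two bonds are chosen because one is the ring-fusion bond and both lie in ring A, so cutting them opens both rings at once and leaves C7 as the only stereocentre. Any other pair would leave a carbocycle to be made separately. The forward reaction must form the quaternary C10 with C14 cis to C11 and must do so with an unactivated alkyne, which calls for metal catalysis rather than heat.

**C1–C2 of the diene.** Dienyne 11 is cut between its two double bonds into alkenyl iodide 9 and boronate 10. Both double bonds of 11 must be E so that the tether and the oxygen substituent sit on the outside of the s-cis diene. Extended enolisation would create the C10=C1 bond with no control over which C10 substituent ends up cis to C2, whereas a cross-coupling carries two pre-set geometries through unchanged. The price is an ethyl rather than a silyl enol ether, which is why the C3 oxygen is later unmasked oxidatively.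

**C10–C14 and C1–I.** Iodide 9 is traced to terminal alkyne 7 by a retro-carbometalation. Syn addition of methyl and metal across the alkyne fixes C9 trans to the future C2.

**C9–C10.** Diyne 7 is cut to iodide 6, which comes from alcohol 5 and aldehyde 4. The two-carbon alkynylation turns the aldehyde carbon C9 into the methylene that the tether needs.

**Ring reconstitution.** Ynal 4 is traced through epoxide 2 to (R)-carvone 1 by a retro-Eschenmoser–Tanabe fragmentation, which reconnects the carbons that become C4 and C9. Carvone supplies the C7 stereocentre with its isopropenyl group, and the fragmentation delivers the methyl-capped alkyne and a differentiated aldehyde arm in one operation, with no strong-base alkylation of an alkyne.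

## Alternatives that were turned down

**Alternative 1: decarboxylative radical closure of ring B.** The disconnection is C7–C8. The precursor A1 is a ring A enone whose C10 carries a two-carbon chain ending in an N-(acyloxy)phthalimide and whose C5 carries a 2-(phenylsulfonylmethyl)acrylate acceptor. Single-electron reduction and loss of CO2 would give a primary C8 radical that adds 6-exo to C7; expulsion of the phenylsulfonyl radical then creates the C11=C13 methylene and gives A2, which is identical with compound 19 of the chosen route.
- For: the acrylate arrives in the key step, so the C12 oxidation (steps 11–13 here) and the dienone detour (steps 9–10) are not needed. On endgame economy this alternative is stronger than the chosen one. The closure is polarity-matched and redox-neutral.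
- Against: it forms one bond and one ring. The quaternary C10 must be set enantioselectively beforehand, and A1 needs two different chains on ring A, a long linear build. 6-exo closures are slow, and the C8 radical has a 1,5-hydrogen shift available from C6, whose C–H is both γ to the enone and allylic to the acceptor. Control of C7 rests on the same 1,4 chair argument as in the chosen route, so nothing is gained there.
- In its place the chosen strategy offers both rings and C10 from a single chiral-pool stereocentre, at the cost of functional-group steps between 12 and 19.

**Alternative 2: biomimetic transannular closure.** The disconnection is C5–C10 alone, across the ten-membered ring of germacrene A methyl ester A3. Protonation at C1, attack of C5 on the C10 cation and loss of H5 would give methyl eudesma-4,11(13)-dien-12-oate A4.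
- For: one proton forms both six-membered rings, the medium ring transmits C7 to C10, and the acrylate is already present. In bond-forming economy it is the shortest of all.
- Against: A3 is itself the hard part, an E,E-cyclodeca-1,5-diene that is prone to Cope rearrangement and is acid-labile. The C4 cation can lose a proton from C3, C5 or C15, so the 4-ene is one of three alkene isomers. A4 has no oxygen at C3, and an allylic oxidation would have to choose C3 over C6 next to a tetrasubstituted alkene with the acrylate present.
- The chosen strategy fixes the alkene position and brings the C3 oxygen in with the diene.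

**Alternative 3: anodic dienol ether–allylsilane coupling.** The disconnection is C6–C7. The precursor A5 is a ring A extended silyl dienol ether with an allylsilane chain on C10. Anodic oxidation would give a radical cation that the allylsilane traps at C6; loss of silicon releases the isopropenyl group and the enone, giving (+)-α-cyperone A6, identical with compound 15.
- For: two nucleophiles are coupled by umpolung, and 15 is reached without the ether oxidation and conjugate reduction (steps 9–10). From 15 onward it is equal to the chosen route.
- Against: again one bond and one ring, with C10 needed beforehand in enantioenriched form. The radical cation can be trapped at C4 as well as at C6, both through six-membered transition states. C7 is set only by remote induction from C10.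
- The chosen strategy sets C10 from C7, a stereocentre that is bought, and makes ring A in the same step.

Key step: step 8

## Route

Step 1
Reactants: 1 (R)-(−)-carvone
Product: 2 (1R,4R,6R)-1-methyl-4-(prop-1-en-2-yl)-7-oxabicyclo[4.1.0]heptan-2-one (carvone 2,3-epoxide, oxirane trans to the isopropenyl group)
Conditions: H2O2 (30% aq), NaOH (cat.), MeOH, 0 °C
Reagents that add atoms: hydrogen peroxide, OO
Why: Weitz–Scheffer epoxidation: the hydroperoxide anion adds in conjugate fashion to the enone only, so the isopropenyl group is untouched; attack anti to the C5 substituent should give mainly the trans epoxide, and both new centres are destroyed in step 2.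

Step 2
Reactants: 2 carvone 2,3-epoxide
Product: 4 (3S)-3-(prop-1-en-2-yl)hept-5-ynal, via tosylhydrazone 3 (not isolated)
Conditions: TsNHNH2, CH2Cl2/AcOH, −20 °C to rt
Reagents that add atoms: none
Why: Eschenmoser–Tanabe fragmentation: the hydrazone opens the oxirane, and loss of N2 and sulfinate cleaves the former C2–C3 bond of carvone to give the methyl-capped alkyne (C15–C4≡C5) and the aldehyde (C9); the stereocentre (C7) is β to the aldehyde and is not touched.

Step 3
Reactants: 4 (3S)-3-(prop-1-en-2-yl)hept-5-ynal
Product: 5 (3S)-3-(prop-1-en-2-yl)hept-5-yn-1-ol
Conditions: NaBH4, MeOH, 0 °C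
Reagents that add atoms: none
Why: Borohydride reduction of an aldehyde; alkyne and alkene are inert.

Step 4
Reactants: 5 (3S)-3-(prop-1-en-2-yl)hept-5-yn-1-ol
Product: 6 (5S)-7-iodo-5-(prop-1-en-2-yl)hept-2-yne
Conditions: I2, PPh3, imidazole, CH2Cl2, 0 °C to rt
Reagents that add atoms: iodine, II
Why: Appel-type (Garegg–Samuelsson) iodination of an unhindered primary alcohol under neutral conditions.

Step 5
Reactants: 6 (5S)-7-iodo-5-(prop-1-en-2-yl)hept-2-yne
Product: 7 (5R)-5-(prop-1-en-2-yl)nona-1,7-diyne
Conditions: LiC≡CH·H2NCH2CH2NH2, DMSO, 10 °C to rt
Reagents that add atoms: lithium acetylide (ethylenediamine complex), [Li+].[C-]#C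
Why: SN2 alkylation of an acetylide by a primary iodide in a dipolar aprotic solvent adds C10 and C1; the acetylide is too weak a base to isomerise the internal alkyne.

Step 6
Reactants: 7 (5R)-5-(prop-1-en-2-yl)nona-1,7-diyne
Product: 9 (1E,5R)-1-iodo-2-methyl-5-(prop-1-en-2-yl)non-1-en-7-yne, via alkenyldimethylalane 8 (not isolated)
Conditions: Me3Al, Cp2ZrCl2 (cat.), H2O (1 equiv), CH2Cl2, −20 °C; then I2, THF, −20 to 0 °C
Reagents that add atoms: trimethylaluminium, C[Al](C)C; iodine, II
Why: Negishi zirconium-catalysed carboalumination: methyl and aluminium add syn across the terminal alkyne with methyl on the internal carbon, and iodinolysis with retention gives the E-iodide (C9 trans to iodine); the internal alkyne and the 1,1-disubstituted alkene react far more slowly under these conditions.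

Step 7
Reactants: 9 (1E,5R)-1-iodo-2-methyl-5-(prop-1-en-2-yl)non-1-en-7-yne; 10 (E)-2-(2-ethoxyethenyl)-4,4,5,5-tetramethyl-1,3,2-dioxaborolane
Product: 11 (1E,3E,7R)-1-ethoxy-4-methyl-7-(prop-1-en-2-yl)undeca-1,3-dien-9-yne
Conditions: Pd(PPh3)4 (5 mol %), K3PO4 (aq), THF, 60 °C
Reagents that add atoms: none
Why: Suzuki–Miyaura coupling proceeds with retention at both sp2 carbons, so the E,E geometry of the dienyl ether is fixed by the two partners; the basic medium leaves the enol ether intact.

Step 8
Reactants: 11 (1E,3E,7R)-1-ethoxy-4-methyl-7-(prop-1-en-2-yl)undeca-1,3-dien-9-yne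
Product: 12 3α-ethoxyeudesma-1,4,11-triene (7β-isopropenyl, 10β-methyl)
Conditions: Ni(cod)2 (10 mol %), P(O-C6H4-2-Ph)3 (30 mol %), THF (0.02 M), 25 to 50 °C
Reagents that add atoms: none
Why: Zerovalent nickel with one bulky phosphite binds the alkyne and the C10=C1 alkene, and oxidative cyclisation joins C5 to C10 to give a divalent nickel metallacycle in which C4 is a vinyl ligand and C1–C2–C3 an allyl ligand; reductive elimination from the C3-bound form then joins C3 to C4 and returns zerovalent nickel. The closest known reaction type is the Ni(cod)2/triaryl phosphite-catalysed intramolecular [4+2] cycloaddition of dienynes, which runs near room temperature with unactivated alkynes, whereas the thermal reaction of this electron-rich pair with a fully substituted diene terminus would need forcing conditions. Ring B closes first, as a six-membered ring across the four-carbon tether C6–C9 (C5–C10 bond); ring A closes second, as a cyclohexa-1,4-diene through the C3–C4 bond, so the overall mode is a terminally tethered [4+2] annulation. C10 is controlled by the C7 stereocentre: in the chair-like forming ring B the metallacycle holds C1 equatorial and C14 axial, and the isopropenyl group takes the equatorial position, which places C14 cis to C11. C3 is set by suprafacial addition to the E,E-diene, which puts the ethoxy group trans to C14 (3α); this centre is removed in step 9. The step needs cyclisation to outrun alkyne oligomerisation, which dilution and the chelating substrate should secure, and it needs one face of C10, which the equatorial preference at C7 should secure. The defined E,E geometry of 11 keeps tether and ethoxy group on the outside of the s-cis diene, and the alkyne leaves C5 sp2, so the C4=C5 alkene needed in step 16 is formed directly.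

Step 9
Reactants: 12 3α-ethoxyeudesma-1,4,11-triene
Product: 13 eudesma-1,4,11-trien-3-one
Conditions: DDQ, CH2Cl2/pH 7 buffer, 0 °C
Reagents that add atoms: water, O
Why: DDQ oxidation of an allylic ether: hydride abstraction from the doubly allylic, α-alkoxy C3–H gives a stabilised oxocarbenium ion, water adds, and the hemiketal collapses to the cross-conjugated dienone with loss of ethanol; the quaternary C10 blocks aromatisation.

Step 10
Reactants: 13 eudesma-1,4,11-trien-3-one
Product: 15 (+)-α-cyperone (eudesma-4,11-dien-3-one), via silyl dienol ether 14 (not isolated)
Conditions: [(Ph3P)CuH]6 (5 mol %), PhMe2SiH, toluene, rt; then 1 M HCl, THF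
Reagents that add atoms: none
Why: Copper hydride conjugate reduction delivers hydride to C1, the β-carbon of the disubstituted enone arm; the tetrasubstituted C4=C5 arm is far more hindered and the isopropenyl group is not a substrate. Protonation of the silyl dienol ether at C2 gives the conjugated 4-en-3-one.

Step 11
Reactants: 15 (+)-α-cyperone
Product: 17 3-oxoeudesma-4,11(13)-dien-12-al, via allylic alcohol 16 (not isolated)
Conditions: SeO2 (cat.), t-BuOOH, CH2Cl2, rt; then MnO2, CH2Cl2, rt
Reagents that add atoms: selenium dioxide, O=[Se]=O; tert-butyl hydroperoxide, CC(C)(C)OO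
Why: Selenium dioxide allylic oxidation (ene reaction, then [2,3] shift) attacks the only electron-rich alkene, the isopropenyl group, while the C4=C5 alkene is deactivated as an enone; MnO2 converges the alcohol and any aldehyde already formed on the enal.

Step 12
Reactants: 17 3-oxoeudesma-4,11(13)-dien-12-al
Product: 18 3-oxoeudesma-4,11(13)-dien-12-oic acid
Conditions: NaClO2, NaH2PO4, 2-methylbut-2-ene, t-BuOH/H2O, 0 °C to rt
Reagents that add atoms: sodium chlorite, [Na+].[O-]Cl=O
Why: Pinnick oxidation converts the 2-substituted acrolein to the acrylic acid without touching the enone; the scavenger removes hypochlorous acid.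

Step 13
Reactants: 18 3-oxoeudesma-4,11(13)-dien-12-oic acid
Product: 19 methyl 3-oxoeudesma-4,11(13)-dien-12-oate
Conditions: MeI, K2CO3, DMF, rt
Reagents that add atoms: iodomethane, CI
Why: O-alkylation of the carboxylate; K2CO3 is too weak a base to enolise the enone.

Step 14
Reactants: 19 methyl 3-oxoeudesma-4,11(13)-dien-12-oate
Product: 20 methyl 3β-hydroxyeudesma-4,11(13)-dien-12-oate
Conditions: NaBH4, CeCl3·7H2O, MeOH, −78 °C
Reagents that add atoms: none
Why: Luche 1,2-reduction: hydride should add to C3 from the α face, anti to the axial C14 methyl that shields the β face of ring A, giving the equatorial 3β-alcohol; at −78 °C the acrylate and the ester should not react.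

Step 15
Reactants: 20 methyl 3β-hydroxyeudesma-4,11(13)-dien-12-oate; 21 angelic acid
Product: 23 methyl 3β-angeloyloxyeudesma-4,11(13)-dien-12-oate, via mixed anhydride 22 (not isolated)
Conditions: 2,4,6-Cl3C6H2COCl, Et3N, toluene, rt; then 20, 75 °C
Reagents that add atoms: none
Why: Yamaguchi esterification through the trichlorobenzoyl mixed anhydride acylates the hindered allylic alcohol with retention at C3; no nucleophilic catalyst is used, because reversible conjugate addition to the angelate is the path to the tiglate.

Step 16
Reactants: 23 methyl 3β-angeloyloxyeudesma-4,11(13)-dien-12-oate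
Product: 24 methyl 3β-angeloyloxy-5α-hydroperoxyeudesma-4(15),11(13)-dien-12-oate (target)
Conditions: O2, hν (visible), tetraphenylporphyrin (cat.), CH2Cl2, 0 °C
Reagents that add atoms: dioxygen, O=O
Why: Schenck ene reaction: singlet oxygen attacks the only electron-rich alkene, C4=C5, from the α face, because the β face is shielded by the axial C14 methyl and the 3β-ester, bonds to C5 and abstracts a hydrogen from C15, which moves the double bond to the exocyclic position and sets C5 with the hydroperoxide trans to C14. On the α face the C6 hydrogen is equatorial and poorly aligned, and the acrylate and angelate alkenes are electron-poor.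

## Compound list

1 | (R)-(−)-carvone | CC1=CC[C@H](CC1=O)C(C)=C | starting material
2 | (1R,4R,6R)-1-methyl-4-(prop-1-en-2-yl)-7-oxabicyclo[4.1.0]heptan-2-one | C[C@@]12O[C@@H]1C[C@H](CC2=O)C(C)=C | intermediate
3 | p-toluenesulfonylhydrazone of 2 | C[C@@]12O[C@@H]1C[C@H](CC2=NNS(=O)(=O)c1ccc(C)cc1)C(C)=C | intermediate (not isolated)
4 | (3S)-3-(prop-1-en-2-yl)hept-5-ynal | CC#CC[C@@H](CC=O)C(C)=C | intermediate
5 | (3S)-3-(prop-1-en-2-yl)hept-5-yn-1-ol | CC#CC[C@@H](CCO)C(C)=C | intermediate
6 | (5S)-7-iodo-5-(prop-1-en-2-yl)hept-2-yne | CC#CC[C@@H](CCI)C(C)=C | intermediate
7 | (5R)-5-(prop-1-en-2-yl)nona-1,7-diyne | CC#CC[C@@H](CCC#C)C(C)=C | intermediate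
8 | dimethyl[(1E,5R)-2-methyl-5-(prop-1-en-2-yl)non-1-en-7-yn-1-yl]alane | CC#CC[C@@H](CC/C(C)=C/[Al](C)C)C(C)=C | intermediate (not isolated)
9 | (1E,5R)-1-iodo-2-methyl-5-(prop-1-en-2-yl)non-1-en-7-yne | CC#CC[C@@H](CC/C(C)=C/I)C(C)=C | intermediate
10 | (E)-2-(2-ethoxyethenyl)-4,4,5,5-tetramethyl-1,3,2-dioxaborolane | CCO/C=C/B1OC(C)(C)C(C)(C)O1 | starting material
11 | (1E,3E,7R)-1-ethoxy-4-methyl-7-(prop-1-en-2-yl)undeca-1,3-dien-9-yne | CC#CC[C@@H](CC/C(C)=C/C=C/OCC)C(C)=C | intermediate
12 | 3α-ethoxyeudesma-1,4,11-triene | C=C(C)[C@@H]1CC[C@@]2(C)C=C[C@@H](OCC)C(C)=C2C1 | intermediate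
13 | eudesma-1,4,11-trien-3-one | C=C(C)[C@@H]1CC[C@@]2(C)C=CC(=O)C(C)=C2C1 | intermediate
14 | 3-(dimethylphenylsilyloxy)eudesma-2,4,11-triene | C=C(C)[C@@H]1CC[C@@]2(C)CC=C(O[Si](C)(C)c3ccccc3)C(C)=C2C1 | intermediate (not isolated)
15 | (+)-α-cyperone (eudesma-4,11-dien-3-one) | C=C(C)[C@@H]1CC[C@@]2(C)CCC(=O)C(C)=C2C1 | intermediate
16 | 12-hydroxyeudesma-4,11(13)-dien-3-one | C=C(CO)[C@@H]1CC[C@@]2(C)CCC(=O)C(C)=C2C1 | intermediate (not isolated)
17 | 3-oxoeudesma-4,11(13)-dien-12-al | C=C(C=O)[C@@H]1CC[C@@]2(C)CCC(=O)C(C)=C2C1 | intermediate
18 | 3-oxoeudesma-4,11(13)-dien-12-oic acid | C=C(C(=O)O)[C@@H]1CC[C@@]2(C)CCC(=O)C(C)=C2C1 | intermediate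
19 | methyl 3-oxoeudesma-4,11(13)-dien-12-oate | C=C(C(=O)OC)[C@@H]1CC[C@@]2(C)CCC(=O)C(C)=C2C1 | intermediate
20 | methyl 3β-hydroxyeudesma-4,11(13)-dien-12-oate | C=C(C(=O)OC)[C@@H]1CC[C@@]2(C)CC[C@H](O)C(C)=C2C1 | intermediate
21 | angelic acid ((Z)-2-methylbut-2-enoic acid) | C/C=C(/C)C(=O)O | starting material
22 | angelic 2,4,6-trichlorobenzoic anhydride | C/C=C(/C)C(=O)OC(=O)c1c(Cl)cc(Cl)cc1Cl | intermediate (not isolated)
23 | methyl 3β-angeloyloxyeudesma-4,11(13)-dien-12-oate | C=C(C(=O)OC)[C@@H]1CC[C@@]2(C)CC[C@H](OC(=O)/C(C)=C\C)C(C)=C2C1 | intermediate
24 | methyl 3β-angeloyloxy-5α-hydroperoxyeudesma-4(15),11(13)-dien-12-oate | C=C(C(=O)OC)[C@@H]1CC[C@@]2(C)CC[C@H](OC(=O)/C(C)=C\C)C(=C)[C@]2(OO)C1 | target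

## Step count and least certain steps

Total step count: 16. Longest linear sequence: 16 steps from 1 (10 and 21 are purchased).

**Step 8 (key step).** The most likely failures are incomplete facial selectivity at C10 and diversion of the nickel intermediate into alkyne oligomerisation. The first arises because an axial isopropenyl group or a boat-like tether costs little when C5 is sp-hybridised. The second arises because the inside methyl on C10 raises the energy of the s-cis diene, and because a 1-alkoxydiene is a less-tested partner. The fallback sets out from 1, returns at 15 and gives up the cycloaddition. Conjugate reduction of 1 with LiBH(s-Bu)3 gives (2R,5R)-dihydrocarvone F1. Condensation with (R)-1-phenylethylamine gives the imine F2. Michael addition of its secondary enamine tautomer to pent-1-en-3-one, on the face set by the auxiliary, gives the adduct imine F3, which aqueous acetic acid hydrolyses to the 1,5-diketone F4 (methyl cis to isopropenyl). NaOMe in methanol then closes ring A by aldol condensation to give 15. Steps 11 to 16 are unchanged.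

**Step 9.** The risk is capture of the delocalised cation by water at C1 or C5 rather than C3, or slow hydride abstraction next to the C4 methyl. The fallback sets out from 12 and returns at 15. KOt-Bu in DMSO isomerises the doubly allylic ether to the conjugated dienyl ether 3-ethoxyeudesma-2,4,11-triene F5, by deprotonation at C3 and reprotonation at the less hindered C1. Aqueous oxalic acid in THF then hydrolyses F5 by protonation at C2 directly to 15, which also makes step 10 unnecessary.

**Step 11.** The risk is low conversion and over-oxidation, because a 1,1-disubstituted alkene is a slow ene partner for selenium dioxide, and competing oxidation at C2 next to the ketone on prolonged reaction. The fallback sets out from 15 and returns at 17. Ene-type chlorination of the isopropenyl group with Ca(OCl)2 and solid CO2 in CH2Cl2/H2O gives 12-chloroeudesma-4,11(13)-dien-3-one F6. Oxidation of the allylic chloride with Me3NO in DMSO gives 17.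

**Step 14.** The risk is poor facial selectivity, because the C4 methyl disfavours the equatorial 3β-alcohol through allylic strain, and conjugate reduction of the acrylate if the temperature rises. The fallback sets out from 19 and returns at 23. The epimeric methyl 3α-hydroxyeudesma-4,11(13)-dien-12-oate F7 formed in the reduction is separated and esterified with 21 under Mitsunobu conditions (PPh3, diisopropyl azodicarboxylate, toluene, 0 °C to rt), which inverts C3 and gives 23 directly, so both epimers converge.

**Step 16.** The risks are abstraction of the axial C3 hydrogen geminal to the ester instead of a C15 hydrogen, attack on the β face with abstraction of the axial C6 hydrogen, and loss of the tertiary allylic hydroperoxide during isolation. The fallback sets out from 20 and returns at 24, and it moves the ene reaction ahead of the acylation.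
- Silylation of 20 (t-BuMe2SiOTf, 2,6-lutidine) gives the 3β-silyl ether F8, whose bulk shields the β face more strongly and which carries no ester.
- The Schenck ene reaction of F8 gives the 5α-hydroperoxide F9.
- 2-Methoxypropene with pyridinium p-toluenesulfonate masks it as the peroxyketal F10.
- Bu4NF buffered with AcOH removes the silyl group to give the alcohol F11.
- Yamaguchi esterification with 21, as in step 15, gives the angelate peroxyketal F12.
- AcOH in THF/H2O releases 24.

## Further compounds

F1 | step 8 | (2R,5R)-dihydrocarvone | C[C@@H]1CC[C@H](CC1=O)C(C)=C
F2 | step 8 | imine of F1 with (R)-1-phenylethylamine | C[C@@H]1CC[C@H](C/C1=N\[C@H](C)c1ccccc1)C(C)=C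
F3 | step 8 | Michael adduct imine (2-methyl-2-(3-oxopentyl)-5-isopropenylcyclohexanone N-[(R)-1-phenylethyl]imine) | C=C(C)[C@@H]1CC[C@@](C)(CCC(=O)CC)C(=N[C@H](C)c2ccccc2)C1
F4 | step 8 | 2-methyl-2-(3-oxopentyl)-5-(prop-1-en-2-yl)cyclohexanone (methyl cis to isopropenyl) | C=C(C)[C@@H]1CC[C@@](C)(CCC(=O)CC)C(=O)C1
F5 | step 9 | 3-ethoxyeudesma-2,4,11-triene | C=C(C)[C@@H]1CC[C@@]2(C)CC=C(OCC)C(C)=C2C1
F6 | step 11 | 12-chloroeudesma-4,11(13)-dien-3-one | C=C(CCl)[C@@H]1CC[C@@]2(C)CCC(=O)C(C)=C2C1
F7 | step 14 | methyl 3α-hydroxyeudesma-4,11(13)-dien-12-oate | C=C(C(=O)OC)[C@@H]1CC[C@@]2(C)CC[C@@H](O)C(C)=C2C1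
F8 | step 16 | methyl 3β-(tert-butyldimethylsilyloxy)eudesma-4,11(13)-dien-12-oate | C=C(C(=O)OC)[C@@H]1CC[C@@]2(C)CC[C@H](O[Si](C)(C)C(C)(C)C)C(C)=C2C1
F9 | step 16 | methyl 3β-(tert-butyldimethylsilyloxy)-5α-hydroperoxyeudesma-4(15),11(13)-dien-12-oate | C=C(C(=O)OC)[C@@H]1CC[C@@]2(C)CC[C@H](O[Si](C)(C)C(C)(C)C)C(=C)[C@]2(OO)C1
F10 | step 16 | 2-methoxyprop-2-yl peroxyketal of F9 | C=C(C(=O)OC)[C@@H]1CC[C@@]2(C)CC[C@H](O[Si](C)(C)C(C)(C)C)C(=C)[C@]2(OOC(C)(C)OC)C1
F11 | step 16 | methyl 3β-hydroxy-5α-(2-methoxyprop-2-ylperoxy)eudesma-4(15),11(13)-dien-12-oate | C=C(C(=O)OC)[C@@H]1CC[C@@]2(C)CC[C@H](O)C(=C)[C@]2(OOC(C)(C)OC)C1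
F12 | step 16 | methyl 3β-angeloyloxy-5α-(2-methoxyprop-2-ylperoxy)eudesma-4(15),11(13)-dien-12-oate | C=C(C(=O)OC)[C@@H]1CC[C@@]2(C)CC[C@H](OC(=O)/C(C)=C\C)C(=C)[C@]2(OOC(C)(C)OC)C1
A1 | alternative 1 | ring A enone with C10 chain ending in an N-(acyloxy)phthalimide and a methyl 2-(phenylsulfonylmethyl)but-2-enoate acceptor on C5 (alkene geometry immaterial) | COC(=O)C(CS(=O)(=O)c1ccccc1)=CCC1=C(C)C(=O)CC[C@]1(C)CCC(=O)ON1C(=O)c2ccccc2C1=O
A2 | alternative 1 | methyl 3-oxoeudesma-4,11(13)-dien-12-oate | C=C(C(=O)OC)[C@@H]1CC[C@@]2(C)CCC(=O)C(C)=C2C1
A3 | alternative 2 | germacrene A methyl ester (methyl (1(10)E,4E)-germacra-1(10),4,11(13)-trien-12-oate) | C=C(C(=O)OC)[C@@H]1CC/C(C)=C/CC/C(C)=C/C1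
A4 | alternative 2 | methyl eudesma-4,11(13)-dien-12-oate | C=C(C(=O)OC)[C@@H]1CC[C@@]2(C)CCCC(C)=C2C1
A5 | alternative 3 | ring A extended silyl dienol ether with an allylsilane chain on C10 (allylsilane geometry immaterial) | C=C1C(C)=C(O[Si](C)(C)C(C)(C)C)CC[C@]1(C)CCC=C(C)C[Si](C)(C)C
A6 | alternative 3 | (+)-α-cyperone | C=C(C)[C@@H]1CC[C@@]2(C)CCC(=O)C(C)=C2C1
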